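**Plan**

- Retrosynthesis, in order of cutting: (a) the C–S and C–N bonds of the thiazine dioxide (hypotaurine + naphthoquinone); (b) quinone back to a 1,4-dimethoxynaphthalene; (c) the lactone C(=O)–O bond of ring B (dienol of an enal + aryl carboxylic acid); (d) the formyl carbon and the C-methyl group, back to an α-aryl cyclohexanone; (e) the ring A CH2–C(quaternary) bond, by a retro-semipinacol shift to an achiral 1-(1-arylvinyl)cyclopentanol; (f) the aryl–vinyl bond, back to a symmetric dibromonaphthalene.
- Forward: naphthalene core (aryne + 2-methoxyfuran), vinyl carbinol (Suzuki), ring A by a ring-expanding 1,2-shift, then C-methyl, aryl ester, enol triflate and formyl group, then ring B (seven-membered dienol lactone), quinone, and the thiazine dioxide ring last.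
- Feature used by the key event: in ring A the quaternary carbon is benzylic (bonded to the naphthalene) and its other sp2 ring neighbour is the carbon that carries the exocyclic O–CH= of ring B. Written as a ketone carbon, that neighbour can start as the carbinol carbon of a cyclopentanol, so a cation at the benzylic carbon pulls a ring CH2 across.
- Stereochemistry: the only stereocentre (the quaternary benzylic carbon, S) is set in step 5 by a chiral Brønsted acid. It bears no hydrogen and is not touched again. The uncontrolled methyl-bearing centre made in step 6 becomes sp2 in step 8.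

Key step: step 5

Assumption: the (R)-configured acid of step 5 is taken to give the (S)-ketone; if the sense of induction is the opposite, the (S)-acid is used (both antipodes are accessible) and nothing else changes.

**Route**

Step 1
Reactants: 1 1,2,4,5-tetrabromobenzene; 2 2-methoxyfuran
Product: 6 6,7-dibromo-4-methoxynaphthalen-1-ol, via aryllithium 3 (not isolated), via 4,5-dibromobenzyne 4 (not isolated), via bridged ketal cycloadduct 5 (not isolated)
Conditions: n-BuLi (1.05 equiv), 2 (3 equiv), toluene, −23 °C to rt; then 1 M HCl, THF, rt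
Reagents that add atoms: none
Why: One bromine–lithium exchange and loss of LiBr should give the symmetric aryne, which is trapped by 2-methoxyfuran in an aryne Diels–Alder reaction; the bridged ketal opens under acid and aromatises to the 4-methoxy-1-naphthol, and the symmetry of the aryne leaves no regiochemical question.

Step 2
Reactants: 6 6,7-dibromo-4-methoxynaphthalen-1-ol
Product: 7 6,7-dibromo-1,4-dimethoxynaphthalene
Conditions: MeI, K2CO3, acetone, 50 °C
Reagents that add atoms: iodomethane CI
Why: Williamson ether synthesis on the naphthol; the hydroquinone dimethyl ether masks the later quinone through all basic, acidic and palladium steps.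

Step 3
Reactants: 8 1-ethynylcyclopentan-1-ol
Product: 9 1-[1-(4,4,5,5-tetramethyl-1,3,2-dioxaborolan-2-yl)ethenyl]cyclopentan-1-ol
Conditions: B2pin2, (SIMes)CuCl (chloro[1,3-bis(2,4,6-trimethylphenyl)imidazolidin-2-ylidene]copper, 5 mol %), NaOt-Bu (5 mol %), MeOH (2 equiv), THF, −50 °C to rt
Reagents that add atoms: bis(pinacolato)diboron CC1(C)OB(OC1(C)C)B1OC(C)(C)C(C)(C)O1
Why: Copper-catalysed Markovnikov (α-selective) hydroboration of a terminal alkyne; with an N-aryl carbene on monovalent copper and a propargylic oxygen the boryl group should go to the internal carbon, and methanol protonates the alkenylcopper.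

Step 4
Reactants: 7 6,7-dibromo-1,4-dimethoxynaphthalene; 9 1-[1-(4,4,5,5-tetramethyl-1,3,2-dioxaborolan-2-yl)ethenyl]cyclopentan-1-ol
Product: 10 1-[1-(3-bromo-5,8-dimethoxynaphthalen-2-yl)ethenyl]cyclopentan-1-ol
Conditions: 7 (2 equiv), PdCl2(dppf) (5 mol %), K3PO4, 1,4-dioxane/H2O, 80 °C
Reagents that add atoms: none
Why: Suzuki–Miyaura coupling; the two bromides of 7 are equivalent, and the first coupling puts a bulky 1,1-disubstituted alkenyl group next to the second bromide, which together with the excess of 7 should stop the reaction at mono-coupling.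

Step 5
Reactants: 10 1-[1-(3-bromo-5,8-dimethoxynaphthalen-2-yl)ethenyl]cyclopentan-1-ol
Product: 12 (2S)-2-(3-bromo-5,8-dimethoxynaphthalen-2-yl)-2-methylcyclohexan-1-one, via benzylic cation 11 (not isolated)
Conditions: (R)-3,3'-bis(2,4,6-triisopropylphenyl)-1,1'-binaphthalene-2,2'-diyl N-(trifluoromethanesulfonyl)phosphoramide (10 mol %), toluene, 4 Å MS, −40 to −20 °C
Reagents that add atoms: none
Why: Proposed new method: the strong chiral Brønsted acid should protonate the terminal CH2 of the 1,1-disubstituted styrene to give the tertiary benzylic cation 11 as a contact ion pair whose anion is hydrogen-bonded to the adjacent tertiary OH, after which one ring CH2 of the cyclopentanol shifts from the carbinol carbon to the cationic carbon and the carbinol carbon becomes the protonated ketone that hands the proton back to the catalyst (protio-semipinacol rearrangement). The closest known reaction type is the chiral-acid-catalysed protio-semipinacol ring expansion of 1-(1-arylvinyl)cyclopropanols and 1-(1-arylvinyl)cyclobutanols, together with the halonium-triggered asymmetric semipinacol shifts of the same class of allylic alcohol; what is new is the unstrained five-membered carbinol, for which the driving force is carbonyl formation at the expense of the benzylic cation instead of strain release. Ring A is closed by a 1,2-alkyl shift, a five-to-six ring expansion in which the CH2–C(quaternary) bond forms as the CH2–C(carbinol) bond breaks. The new stereocentre is controlled by the catalyst alone: the cation is planar, the two ring CH2 groups are enantiotopic, and the chiral anion held at the OH decides which CH2 migrates onto which face. The step needs rearrangement to outrun ionisation of the tertiary allylic alcohol (diene formation) and capture of the cation by a neighbouring group; the shift that ends in a carbonyl is fast, and the ortho substituent of the arene is bromine, which cannot close a ring onto the cation as an ester would (phthalide formation). The quaternary centre so formed carries no hydrogen and cannot be epimerised by any later step.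

Step 6
Reactants: 12 (2S)-2-(3-bromo-5,8-dimethoxynaphthalen-2-yl)-2-methylcyclohexan-1-one
Product: 14 (2S)-2-(3-bromo-5,8-dimethoxynaphthalen-2-yl)-2,6-dimethylcyclohexan-1-one (both epimers at C-6), via lithium enolate 13 (not isolated)
Conditions: LiN(i-Pr)2, THF, −78 °C; MeI, −78 to 0 °C
Reagents that add atoms: iodomethane CI
Why: Enolate C-alkylation at the only enolisable α-carbon (the other is quaternary); the new methyl-bearing centre is not controlled and is removed when this carbon becomes sp2 in step 8.

Step 7
Reactants: 14 (2S)-2-(3-bromo-5,8-dimethoxynaphthalen-2-yl)-2,6-dimethylcyclohexan-1-one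
Product: 15 methyl 3-[(1S)-1,3-dimethyl-2-oxocyclohexyl]-5,8-dimethoxynaphthalene-2-carboxylate (both epimers at the methine carbon)
Conditions: CO (1 atm), Pd(OAc)2 (5 mol %), Xantphos (10 mol %), Et3N, MeOH/toluene, 90 °C
Reagents that add atoms: carbon monoxide [C-]#[O+]; methanol CO
Why: Palladium-catalysed alkoxycarbonylation of the aryl bromide (oxidative addition to zerovalent palladium, CO insertion, methanolysis); the wide-bite-angle ligand tolerates the ortho substituent, and excess methanol intercepts the acylpalladium before the ketone enol can.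

Step 8
Reactants: 15 methyl 3-[(1S)-1,3-dimethyl-2-oxocyclohexyl]-5,8-dimethoxynaphthalene-2-carboxylate
Product: 17 methyl 3-[(1S)-1,3-dimethyl-2-(trifluoromethanesulfonyloxy)cyclohex-2-en-1-yl]-5,8-dimethoxynaphthalene-2-carboxylate, via potassium enolate 16 (not isolated)
Conditions: KN(SiMe3)2, THF, −78 °C; PhNTf2, −78 to 0 °C
Reagents that add atoms: N-phenylbis(trifluoromethanesulfonimide) O=S(=O)(N(c1ccccc1)S(=O)(=O)C(F)(F)F)C(F)(F)F
Why: Enol triflate formation from the single possible enolate, as with 2,2,6-trimethylcyclohexanone; O-acylation of this enolate by the neighbouring methyl ester is uphill, so the ester should survive at low temperature.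

Step 9
Reactants: 17 methyl 3-[(1S)-1,3-dimethyl-2-(trifluoromethanesulfonyloxy)cyclohex-2-en-1-yl]-5,8-dimethoxynaphthalene-2-carboxylate
Product: 18 methyl 3-[(1S)-2-formyl-1,3-dimethylcyclohex-2-en-1-yl]-5,8-dimethoxynaphthalene-2-carboxylate
Conditions: CO (1 atm), Et3SiH, Pd(OAc)2 (5 mol %), dppp (5 mol %), Et3N, DMF, 70 °C
Reagents that add atoms: carbon monoxide [C-]#[O+]
Why: Palladium-catalysed reductive carbonylation (formylation) of the enol triflate: oxidative addition, CO insertion, hydride transfer from the silane and reductive elimination give the tetrasubstituted enal, a cyclocitral-type aldehyde.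

Step 10
Reactants: 18 methyl 3-[(1S)-2-formyl-1,3-dimethylcyclohex-2-en-1-yl]-5,8-dimethoxynaphthalene-2-carboxylate
Product: 19 3-[(1S)-2-formyl-1,3-dimethylcyclohex-2-en-1-yl]-5,8-dimethoxynaphthalene-2-carboxylic acid
Conditions: LiOH, THF/MeOH/H2O, 50 °C; then 1 M HCl to pH 3
Reagents that add atoms: lithium hydroxide [Li+].[OH-]
Why: Saponification of the methyl ester; the aldehyde has no α-hydrogen and sits on a tetrasubstituted alkene, so hydroxide should neither add to it nor condense it.

Step 11
Reactants: 19 3-[(1S)-2-formyl-1,3-dimethylcyclohex-2-en-1-yl]-5,8-dimethoxynaphthalene-2-carboxylic acid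
Product: 21 (S)-dimethoxy tetracyclic dienol lactone (1,4-dimethoxynaphthalene fused through C-6 and C-7 to the seven-membered enol lactone ring B which is fused to ring A), via mixed anhydride 20 (not isolated)
Conditions: 2,4,6-trichlorobenzoyl chloride, Et3N, THF, rt; then DMAP, toluene (2 mM), 80 °C
Reagents that add atoms: none
Why: Yamaguchi activation followed by O-acylation of the dienol: the amine bases remove a γ-hydrogen from the ring CH2 of the enal and the dienol oxygen is acylated by the acylpyridinium within the molecule, which closes ring B and places both double bonds as in the target (enol ester formation of the kind that turns cyclocitral-type enals into 1-acyloxy dienes).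

Step 12
Reactants: 21 (S)-dimethoxy tetracyclic dienol lactone
Product: 22 (S)-naphthoquinone dienol lactone
Conditions: (NH4)2Ce(NO3)6 (2.5 equiv), MeCN/H2O 3:1, 0 °C, 15 min
Reagents that add atoms: water O
Why: Oxidative demethylation of the hydroquinone dimethyl ether by tetravalent cerium; the dimethoxynaphthalene is oxidised at a far lower potential than the acylated dienol, and the short cold exposure should spare the enol lactone.

Step 13
Reactants: 22 (S)-naphthoquinone dienol lactone; 23 hypotaurine (2-aminoethanesulfinic acid)
Product: 27 CNP0348176.1 (target), via sulfonyl hydroquinone 24 (not isolated), via sulfonyl quinone 25 (not isolated), via thiazine hydroquinone 26 (not isolated)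
Conditions: 23 (1.2 equiv), MeCN/EtOH/H2O, rt, open to air
Reagents that add atoms: none
Why: Hypotaurine annulation of a quinone (sulfinate conjugate addition through sulfur, air oxidation, ring-closing conjugate addition of the amine, second air oxidation); the sulfinate should attack the quinone carbon β to the more electron-poor carbonyl, the one whose ring-fusion carbon is para to the lactone carbonyl, so that sulfur ends next to the other carbonyl and nitrogen next to this one, as in the target.

**Compound list**

1 | 1,2,4,5-tetrabromobenzene | Brc1cc(Br)c(Br)cc1Br | starting material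
2 | 2-methoxyfuran | COc1ccco1 | starting material
3 | (2,4,5-tribromophenyl)lithium | [Li]c1cc(Br)c(Br)cc1Br | intermediate
4 | 4,5-dibromobenzyne | BrC1=CC#CC=C1Br | intermediate
5 | 6,7-dibromo-1-methoxy-1,4-dihydro-1,4-epoxynaphthalene | COC12OC(C=C1)c1cc(Br)c(Br)cc12 | intermediate
6 | 6,7-dibromo-4-methoxynaphthalen-1-ol | COc1ccc(O)c2cc(Br)c(Br)cc12 | intermediate
7 | 6,7-dibromo-1,4-dimethoxynaphthalene | COc1ccc(OC)c2cc(Br)c(Br)cc12 | intermediate
8 | 1-ethynylcyclopentan-1-ol | C#CC1(O)CCCC1 | starting material
9 | 1-[1-(4,4,5,5-tetramethyl-1,3,2-dioxaborolan-2-yl)ethenyl]cyclopentan-1-ol | C=C(B1OC(C)(C)C(C)(C)O1)C1(O)CCCC1 | intermediate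
10 | 1-[1-(3-bromo-5,8-dimethoxynaphthalen-2-yl)ethenyl]cyclopentan-1-ol | C=C(c1cc2c(OC)ccc(OC)c2cc1Br)C1(O)CCCC1 | intermediate
11 | 1-(3-bromo-5,8-dimethoxynaphthalen-2-yl)-1-(1-hydroxycyclopentyl)ethylium (ion pair with the catalyst anion) | C[C+](c1cc2c(OC)ccc(OC)c2cc1Br)C1(O)CCCC1 | intermediate
12 | (2S)-2-(3-bromo-5,8-dimethoxynaphthalen-2-yl)-2-methylcyclohexan-1-one | O=C1CCCC[C@@]1(C)c1cc2c(OC)ccc(OC)c2cc1Br | intermediate
13 | lithium (6S)-6-(3-bromo-5,8-dimethoxynaphthalen-2-yl)-6-methylcyclohex-1-en-1-olate | [Li]OC1=CCCC[C@@]1(C)c1cc2c(OC)ccc(OC)c2cc1Br | intermediate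
14 | (2S)-2-(3-bromo-5,8-dimethoxynaphthalen-2-yl)-2,6-dimethylcyclohexan-1-one, both epimers at C-6 | O=C1C(C)CCC[C@@]1(C)c1cc2c(OC)ccc(OC)c2cc1Br | intermediate
15 | methyl 3-[(1S)-1,3-dimethyl-2-oxocyclohexyl]-5,8-dimethoxynaphthalene-2-carboxylate, both epimers at the methine carbon | O=C1C(C)CCC[C@@]1(C)c1cc2c(OC)ccc(OC)c2cc1C(=O)OC | intermediate
16 | potassium (6S)-6-[5,8-dimethoxy-3-(methoxycarbonyl)naphthalen-2-yl]-2,6-dimethylcyclohex-1-en-1-olate | CC1=C(O[K])[C@](C)(c2cc3c(OC)ccc(OC)c3cc2C(=O)OC)CCC1 | intermediate
17 | methyl 3-[(1S)-1,3-dimethyl-2-(trifluoromethanesulfonyloxy)cyclohex-2-en-1-yl]-5,8-dimethoxynaphthalene-2-carboxylate | CC1=C(OS(=O)(=O)C(F)(F)F)[C@](C)(c2cc3c(OC)ccc(OC)c3cc2C(=O)OC)CCC1 | intermediate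
18 | methyl 3-[(1S)-2-formyl-1,3-dimethylcyclohex-2-en-1-yl]-5,8-dimethoxynaphthalene-2-carboxylate | CC1=C(C=O)[C@](C)(c2cc3c(OC)ccc(OC)c3cc2C(=O)OC)CCC1 | intermediate
19 | 3-[(1S)-2-formyl-1,3-dimethylcyclohex-2-en-1-yl]-5,8-dimethoxynaphthalene-2-carboxylic acid | CC1=C(C=O)[C@](C)(c2cc3c(OC)ccc(OC)c3cc2C(O)=O)CCC1 | intermediate
20 | mixed anhydride of 19 with 2,4,6-trichlorobenzoic acid, (S) | CC1=C(C=O)[C@](C)(c2cc3c(OC)ccc(OC)c3cc2C(=O)OC(=O)c2c(Cl)cc(Cl)cc2Cl)CCC1 | intermediate
21 | (S)-dimethoxy tetracyclic dienol lactone: 1,4-dimethoxynaphthalene with the lactone carbonyl on C-6 and the quaternary carbon (CH3, S) on C-7; ring B is Ar–C(=O)–O–CH=C; ring A holds the quaternary carbon, two CH2, CH=C(CH3) and the enol sp2 carbon | CC1=CCC[C@]2(C)C1=COC(=O)c1cc3c(OC)ccc(OC)c3cc12 | intermediate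
22 | (S)-naphthoquinone dienol lactone: as 21 with the dimethoxy ring oxidised to the 1,4-quinone | CC1=CCC[C@]2(C)C1=COC(=O)c1cc3c(cc12)C(=O)C=CC3=O | intermediate
23 | hypotaurine (2-aminoethanesulfinic acid) | NCCS(O)=O | starting material
24 | (S)-sulfonyl hydroquinone: as 22 reduced to the 1,4-diol, with a 2-aminoethylsulfonyl group on the ring carbon next to the hydroxyl-bearing carbon that is para-related to the quaternary-carbon side | CC1=CCC[C@]2(C)C1=COC(=O)c1cc3c(cc12)c(O)cc(S(=O)(=O)CCN)c3O | intermediate
25 | (S)-sulfonyl quinone: quinone form of 24 | CC1=CCC[C@]2(C)C1=COC(=O)c1cc3c(cc12)C(=O)C=C(C3=O)S(=O)(=O)CCN | intermediate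
26 | (S)-thiazine hydroquinone: ring-closed 1,4-diol, dihydro form of the target | CC1=CCC[C@]2(C)C1=COC(=O)c1cc3c(cc12)c(O)c1NCCS(=O)(=O)c1c3O | intermediate
27 | CNP0348176.1, (S) at the quaternary carbon: naphthoquinone fused to a 1,1-dioxo-1,4-thiazine ring (NH next to the carbonyl whose ring-fusion carbon is para to the lactone carbonyl), the seven-membered dienol lactone ring B and the methylcyclohexene ring A | CC1=CCC[C@]2(C)C1=COC(=O)c1cc3c(cc12)C(=O)C1=C(C3=O)S(=O)(=O)CCN1 | target

**Count and risks**

Total steps: 13. Longest linear sequence: 12 steps (steps 1, 2 and 4 to 13, from 1); step 3 is a one-step side branch.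

Steps most likely to fail:

1. Step 5 (proposed new method). What may go wrong: ionisation of the tertiary allylic alcohol and elimination to dienes instead of alkene protonation; slow protonation because the ortho bromine twists the arene out of conjugation with the alkene; a loose ion pair that discriminates poorly between the two migrating CH2 groups. A more acidic confined acid of the imidodiphosphorimidate type would be screened first. The fallback uses known chemistry, sets out from 7 and comes back at 12. Boron–Wittig olefination of cyclopentanone with 1,1-bis(4,4,5,5-tetramethyl-1,3,2-dioxaborolan-2-yl)ethane and lithium 2,2,6,6-tetramethylpiperidide should give 2-(1-cyclopentylideneethyl)-4,4,5,5-tetramethyl-1,3,2-dioxaborolane F1. Suzuki–Miyaura mono-coupling of F1 with 7 (PdCl2(dppf), K3PO4) should give the tetrasubstituted alkene 6-bromo-7-(1-cyclopentylideneethyl)-1,4-dimethoxynaphthalene F2. Shi epoxidation (the fructose-derived ketone in the antipode that gives the R epoxide, KHSO5, K2CO3 buffer, MeCN/H2O, 0 °C) should give (2R)-2-(3-bromo-5,8-dimethoxynaphthalen-2-yl)-2-methyl-1-oxaspiro[2.4]heptane F3. Et2AlCl in toluene at −78 °C should then open the benzylic C–O bond while a ring CH2 migrates with inversion at the benzylic carbon (stereospecific epoxide-to-ketone ring expansion), which gives 12. Here the stereocentre comes from the epoxidation and is handed on by the shift.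

2. Step 13. What may go wrong: attack of the free amine on the activated enol-lactone carbonyl, which opens ring B in competition with the annulation; erosion of site selectivity in the first sulfinate addition, because the directing lactone carbonyl is remote. The fallback sets out from 18 and comes back at 27; it closes ring B last, so that the amine never meets the enol lactone and the site isomers are separated on a robust ester. Oxidation of 18 with (NH4)2Ce(NO3)6 should give the quinone ester F4. Hypotaurine in MeCN/EtOH/H2O under air should take it through the sulfonyl hydroquinone ester F5, the sulfonyl quinone ester F6 and the thiazine hydroquinone ester F7 to the thiazinoquinone ester F8. Me3SnOH in 1,2-dichloroethane at 80 °C should cleave the methyl ester to the thiazinoquinone acid F9. Yamaguchi lactonisation through the mixed anhydride F10 (2,4,6-trichlorobenzoyl chloride, Et3N; DMAP, toluene, 80 °C) should then give 27.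

3. Step 11. What may go wrong: removal of a hydrogen from the ring methyl group instead of the ring CH2, leading to the isomer with an exocyclic methylene; acylation between molecules (oligomers); slow closure of the seven-membered ring. The fallback sets out from 19 and comes back at 21; it replaces base-mediated O-acylation by dehydration of a pseudo-acid. Treatment of 19 with LiN(i-Pr)2 (2.2 equiv, THF, −78 °C) should give the dilithium dienolate carboxylate F11. Kinetic protonation at the α-carbon (AcOH, −78 °C) should give the deconjugated aldehyde acid 3-[(1R)-2-formyl-1,3-dimethylcyclohex-3-en-1-yl]-5,8-dimethoxynaphthalene-2-carboxylic acid F12 (the change of descriptor follows from the priority rules; the spatial arrangement is unchanged). F12 should close to its cyclic hydroxy lactone (pseudo-acid) F13. TsOH (cat.) in toluene at reflux with removal of water should dehydrate F13 to the conjugated dienol lactone 21.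

Further compounds

F1 | step 5 | 2-(1-cyclopentylideneethyl)-4,4,5,5-tetramethyl-1,3,2-dioxaborolane | CC(B1OC(C)(C)C(C)(C)O1)=C1CCCC1
F2 | step 5 | 6-bromo-7-(1-cyclopentylideneethyl)-1,4-dimethoxynaphthalene | CC(=C1CCCC1)c1cc2c(OC)ccc(OC)c2cc1Br
F3 | step 5 | (2R)-2-(3-bromo-5,8-dimethoxynaphthalen-2-yl)-2-methyl-1-oxaspiro[2.4]heptane | C[C@]1(c3cc4c(OC)ccc(OC)c4cc3Br)OC12CCCC2
F4 | step 13 | methyl 3-[(1S)-2-formyl-1,3-dimethylcyclohex-2-en-1-yl]-5,8-dioxo-5,8-dihydronaphthalene-2-carboxylate | CC1=C(C=O)[C@](C)(c2cc3c(cc2C(=O)OC)C(=O)C=CC3=O)CCC1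
F5 | step 13 | sulfonyl hydroquinone ester: 1,4-diol of F4 with a 2-aminoethylsulfonyl group next to the hydroxyl-bearing carbon on the ester side of the ring fusion, (S) | CC1=C(C=O)[C@](C)(c2cc3c(cc2C(=O)OC)c(O)c(S(=O)(=O)CCN)cc3O)CCC1
F6 | step 13 | sulfonyl quinone ester: quinone form of F5, (S) | CC1=C(C=O)[C@](C)(c2cc3c(cc2C(=O)OC)C(=O)C(S(=O)(=O)CCN)=CC3=O)CCC1
F7 | step 13 | thiazine hydroquinone ester: ring-closed 1,4-diol, (S) | CC1=C(C=O)[C@](C)(c2cc3c(cc2C(=O)OC)c(O)c4c(NCCS4(=O)=O)c3O)CCC1
F8 | step 13 | thiazinoquinone methyl ester: the target with ring B open as enal and methyl ester, (S) | CC1=C(C=O)[C@](C)(c2cc3c(cc2C(=O)OC)C(=O)C4=C(NCCS4(=O)=O)C3=O)CCC1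
F9 | step 13 | thiazinoquinone acid: carboxylic acid of F8, (S) | CC1=C(C=O)[C@](C)(c2cc3c(cc2C(O)=O)C(=O)C4=C(NCCS4(=O)=O)C3=O)CCC1
F10 | step 13 | mixed anhydride of F9 with 2,4,6-trichlorobenzoic acid, (S) | CC1=C(C=O)[C@](C)(c2cc3c(cc2C(=O)OC(=O)c5c(Cl)cc(Cl)cc5Cl)C(=O)C4=C(NCCS4(=O)=O)C3=O)CCC1
F11 | step 11 | dilithium dienolate carboxylate of 19, (S) | CC1=CCC[C@@](C)(c2cc3c(OC)ccc(OC)c3cc2C(=O)O[Li])C1=CO[Li]
F12 | step 11 | 3-[(1R)-2-formyl-1,3-dimethylcyclohex-3-en-1-yl]-5,8-dimethoxynaphthalene-2-carboxylic acid, both epimers at the formyl-bearing carbon | CC1=CCC[C@@](C)(c2cc3c(OC)ccc(OC)c3cc2C(O)=O)C1C=O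
F13 | step 11 | hydroxy lactone (pseudo-acid) form of F12: ring B closed as the lactol ester, (R) at the quaternary carbon, epimers at the two new sp3 carbons | CC1=CCC[C@]2(C)C1C(O)OC(=O)c1cc3c(OC)ccc(OC)c3cc12
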